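**Retrosynthetic overview**

1. Target 25 ⇒ enal 19 + butenolide phosphonate 23 (vinylogous Horner–Wadsworth–Emmons olefination, last step).
2. 19 ⇒ 17 ⇒ terminal alkynol 4 + the Grignard reagent of bromide 12 + CO2. One operation makes the bond from the exocyclic vinyl CH (C1′) to the chain CH2 (C2′), the C3–C2 bond, the (Z)-C3=C1′ alkene and the lactone ring A.
3. Enabling feature: in ring A (O1–C2–C3–C4–C5) the exocyclic C3=C1′ alkene is Z, so C2′ and the carbonyl carbon C2 are cis, and the ring oxygen O1 sits on C5, two carbons from C3. This is the pattern of a syn alkyl/carboxyl addition across a terminal alkyne whose homopropargylic alkoxide holds the metal on C3 in a five-membered chelate.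
4. 4 ⇐ 3-methylbut-2-enal + allenylboronate (catalytic asymmetric propargylation sets C5). 12 ⇐ geraniol (oxidation of the E-methyl group, methylenation, hydroboration, bromination).
5. Ring order: ring B (butenolide, step 10, on the phosphonate), then ring A (step 7); the two ring-bearing parts are joined in step 12.

Key step: step 7

Remark: the facial sense of (R)-TRIP in step 1 is assumed by analogy with aryl and alkenyl aldehydes; if the alcohol should prove to be (S), (S)-TRIP is used and nothing else changes.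

**Route**

Step 1
Reactants: 1 3-methylbut-2-enal; 2 allenylboronic acid pinacol ester
Product: 4 (R)-6-methylhept-5-en-1-yn-4-ol, via pinacol borate ester 3 (not isolated)
Conditions: (R)-TRIP (5 mol%), 4 Å molecular sieves, toluene, −20 °C; then aq. NaHCO3
Reagents that add atoms: none
Why: Chiral-phosphoric-acid-catalysed allenylboration of an aldehyde, in which the allenylboronate adds through its γ-carbon in a closed six-membered transition state to give the homopropargylic alcohol, and the phosphate, bound to a boronate oxygen and the formyl hydrogen, selects the aldehyde face that leads to the (R)-carbinol.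

Step 2
Reactants: 5 geraniol
Product: 6 geranyl tert-butyldimethylsilyl ether
Conditions: TBSCl, imidazole, DMF, 0 °C → rt
Reagents that add atoms: tert-butyldimethylsilyl chloride, CC(C)(C)[Si](C)(C)Cl
Why: Standard silylation of a primary allylic alcohol, giving an ether that should survive oxidation, ylide, borane and Grignard conditions.

Step 3
Reactants: 6 geranyl tert-butyldimethylsilyl ether
Product: 8 (2E,6E)-8-(tert-butyldimethylsilyloxy)-2,6-dimethylocta-2,6-dienal, via allylic alcohol 7 (not isolated)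
Conditions: SeO2 (0.3 equiv), salicylic acid (0.1 equiv), t-BuOOH (70% aq.), CH2Cl2, rt; crude product then MnO2, CH2Cl2, rt
Reagents that add atoms: tert-butyl hydroperoxide, CC(C)(C)OO (source of the new oxygen, relayed by selenium dioxide, O=[Se]=O)
Why: SeO2 allylic oxidation (ene reaction, then [2,3]-sigmatropic shift) attacks the E-methyl group of the more electron-rich terminal alkene with E selectivity, and MnO2 then converges the alcohol/aldehyde mixture on the (E)-enal.

Step 4
Reactants: 8 (2E,6E)-8-(tert-butyldimethylsilyloxy)-2,6-dimethylocta-2,6-dienal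
Product: 9 tert-butyl{[(2E,6E)-3,7-dimethylnona-2,6,8-trien-1-yl]oxy}dimethylsilane
Conditions: Ph3PCH3Br, KOtBu, THF, 0 °C → rt
Reagents that add atoms: methyltriphenylphosphonium bromide, C[P+](c1ccccc1)(c1ccccc1)c1ccccc1.[Br-]
Why: Wittig methylenation of an enal, which leaves the existing trisubstituted alkenes untouched.

Step 5
Reactants: 9 tert-butyl{[(2E,6E)-3,7-dimethylnona-2,6,8-trien-1-yl]oxy}dimethylsilane
Product: 11 (3E,7E)-9-(tert-butyldimethylsilyloxy)-3,7-dimethylnona-3,7-dien-1-ol, via B-alkyl-9-BBN adduct 10 (not isolated)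
Conditions: 9-BBN (1.1 equiv), THF, 0 °C → rt; then 3 M NaOH, 30% H2O2, 0 °C → rt
Reagents that add atoms: hydrogen peroxide, OO
Why: Hydroboration–oxidation, in which the bulky borane adds anti-Markovnikov to the only monosubstituted alkene and the two trisubstituted alkenes are too hindered to react.

Step 6
Reactants: 11 (3E,7E)-9-(tert-butyldimethylsilyloxy)-3,7-dimethylnona-3,7-dien-1-ol
Product: 12 {[(2E,6E)-9-bromo-3,7-dimethylnona-2,6-dien-1-yl]oxy}(tert-butyl)dimethylsilane
Conditions: CBr4, PPh3, CH2Cl2, 0 °C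
Reagents that add atoms: carbon tetrabromide, BrC(Br)(Br)Br
Why: Appel bromination of a primary alcohol under neutral conditions that the allylic silyl ether should tolerate.

Step 7
Reactants: 12 {[(2E,6E)-9-bromo-3,7-dimethylnona-2,6-dien-1-yl]oxy}(tert-butyl)dimethylsilane; 4 (R)-6-methylhept-5-en-1-yn-4-ol
Product: 17 (3Z,5R)-3-[(4E,8E)-10-(tert-butyldimethylsilyloxy)-4,8-dimethyldeca-4,8-dien-1-ylidene]-5-(2-methylprop-1-en-1-yl)dihydrofuran-2(3H)-one, via Grignard reagent 13 (not isolated), via bromomagnesium alkoxide 14 (not isolated), via alkenylmagnesium chelate 15 (not isolated), via hydroxy acid 16 (not isolated)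
Conditions: a) 12, Mg, THF, rt; b) 4, MeMgBr (1.0 equiv), THF, −40 °C; c) 13 (1.5 equiv) added to 14, Fe(acac)3 (10 mol%), THF, −40 → 0 °C; d) CO2 (1 atm), −20 °C → rt; e) 1 M HCl to pH 2, 0 °C → rt
Reagents that add atoms: carbon dioxide, O=C=O
Why: Proposed new method: Fe(acac)3 is reduced by 13 to an alkyl ferrate that takes up the alkoxide of 14, so that the chain CH2 is delivered from iron to the terminal alkyne carbon while iron binds the internal carbon in a five-membered oxaferracycle (syn-carbometalation), and iron-to-magnesium exchange gives the chelated alkenylmagnesium 15, which inserts CO2 with retention before acid releases hydroxy acid 16. The closest known reaction types are the iron-catalysed, alkoxide-directed syn-carbomagnesiation of internal homopropargylic alcohols with electrophile capture of the alkenylmagnesium, and the nickel-catalysed methylzincation–carboxylation of homopropargylic alcohols to α-alkylidene-γ-butyrolactones; new here is the combination of a terminal alkyne, a primary alkyl Grignard reagent bearing β-hydrogens and CO2 capture. Ring A closes by 5-exo-trig lactonisation of 16 (hydroxyl and carboxyl hang on the same sp2 carbon C3, so closure does not depend on the alkene geometry), after the transient oxametallacycle 15 has closed by 5-exo-dig addition. No stereocentre is created: C5 keeps the (R) configuration of 4 because its C–O bond is never broken, and the Z geometry of C3=C1′ follows from syn addition of chain and metal and from retention in the carboxylation. The step needs regioselectivity (chain to the terminal carbon, against the usual preference of terminal alkynes), which the two-carbon O–C5–C4 tether secures by allowing only the five-membered metallacycle, and chemoselectivity against deprotonation of the alkyne C–H and β-hydride loss from the alkyl-iron species, which low temperature and intramolecular delivery are expected to favour.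

Step 8
Reactants: 17 (3Z,5R)-3-[(4E,8E)-10-(tert-butyldimethylsilyloxy)-4,8-dimethyldeca-4,8-dien-1-ylidene]-5-(2-methylprop-1-en-1-yl)dihydrofuran-2(3H)-one
Product: 18 (3Z,5R)-3-[(4E,8E)-10-hydroxy-4,8-dimethyldeca-4,8-dien-1-ylidene]-5-(2-methylprop-1-en-1-yl)dihydrofuran-2(3H)-one
Conditions: HF·pyridine, pyridine, THF, 0 °C → rt
Reagents that add atoms: none
Why: Buffered fluoride desilylation of a primary silyl ether, non-basic and only weakly acidic, so the allylic lactone C–O bond and the Z-alkylidene unit should be left alone.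

Step 9
Reactants: 18 (3Z,5R)-3-[(4E,8E)-10-hydroxy-4,8-dimethyldeca-4,8-dien-1-ylidene]-5-(2-methylprop-1-en-1-yl)dihydrofuran-2(3H)-one
Product: 19 (2E,6E)-3,7-dimethyl-10-[(3Z,5R)-5-(2-methylprop-1-en-1-yl)-2-oxodihydrofuran-3(2H)-ylidene]deca-2,6-dienal
Conditions: MnO2 (excess), CH2Cl2, rt
Reagents that add atoms: none
Why: MnO2 oxidation is selective for allylic alcohols and should give the (E)-enal without E/Z isomerisation.

Step 10
Reactants: 20 3-methylbut-2-enoic acid
Product: 22 4-(bromomethyl)furan-2(5H)-one, via dibromo acid 21 (not isolated)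
Conditions: NBS (2.1 equiv), dibenzoyl peroxide (cat.), chlorobenzene, 85 °C; then aq. NaHCO3, rt
Reagents that add atoms: N-bromosuccinimide, O=C1CCC(=O)N1Br
Why: Wohl–Ziegler bromination of both allylic methyl groups, after which the carboxylate displaces the bromide cis to it (5-exo-tet) and closes ring B.

Step 11
Reactants: 22 4-(bromomethyl)furan-2(5H)-one
Product: 23 diethyl [(5-oxo-2,5-dihydrofuran-3-yl)methyl]phosphonate
Conditions: P(OEt)3, toluene, 110 °C
Reagents that add atoms: triethyl phosphite, CCOP(OCC)OCC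
Why: Michaelis–Arbuzov reaction of a primary allylic bromide.

Step 12
Reactants: 19 (2E,6E)-3,7-dimethyl-10-[(3Z,5R)-5-(2-methylprop-1-en-1-yl)-2-oxodihydrofuran-3(2H)-ylidene]deca-2,6-dienal; 23 diethyl [(5-oxo-2,5-dihydrofuran-3-yl)methyl]phosphonate
Product: 25 (3Z,5R)-3-[(4E,8E,10E)-4,8-dimethyl-11-(5-oxo-2,5-dihydrofuran-3-yl)undeca-4,8,10-trien-1-ylidene]-5-(2-methylprop-1-en-1-yl)dihydrofuran-2(3H)-one, via lithiated phosphonate 24 (not isolated)
Conditions: 23 (1.3 equiv), LiHMDS (1.25 equiv), THF, −78 °C; then 19, −78 → 0 °C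
Reagents that add atoms: none
Why: Vinylogous Horner–Wadsworth–Emmons olefination, in which the stabilised dienolate anion 24 attacks the enal through its exocyclic carbon and elimination of phosphate from the equilibrated adduct should give the (E)-alkene, with no free strong base left to touch the lactones or the Z-alkylidene unit.

**Compound list**

1 | 3-methylbut-2-enal | CC(C)=CC=O | starting material
2 | allenylboronic acid pinacol ester, 4,4,5,5-tetramethyl-2-(propa-1,2-dien-1-yl)-1,3,2-dioxaborolane | C=C=CB1OC(C)(C)C(C)(C)O1 | starting material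
3 | pinacol borate ester of 4, 4,4,5,5-tetramethyl-2-{[(4R)-6-methylhept-5-en-1-yn-4-yl]oxy}-1,3,2-dioxaborolane | CC(C)=C[C@H](OB1OC(C)(C)C(C)(C)O1)CC#C | intermediate
4 | (R)-6-methylhept-5-en-1-yn-4-ol | CC(C)=C[C@H](O)CC#C | intermediate
5 | geraniol, (2E)-3,7-dimethylocta-2,6-dien-1-ol | CC(C)=CCC/C(C)=C/CO | starting material
6 | geranyl tert-butyldimethylsilyl ether | CC(C)=CCC/C(C)=C/CO[Si](C)(C)C(C)(C)C | intermediate
7 | (2E,6E)-8-(tert-butyldimethylsilyloxy)-2,6-dimethylocta-2,6-dien-1-ol | OC/C(C)=C/CC/C(C)=C/CO[Si](C)(C)C(C)(C)C | intermediate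
8 | (2E,6E)-8-(tert-butyldimethylsilyloxy)-2,6-dimethylocta-2,6-dienal | O=C/C(C)=C/CC/C(C)=C/CO[Si](C)(C)C(C)(C)C | intermediate
9 | tert-butyl{[(2E,6E)-3,7-dimethylnona-2,6,8-trien-1-yl]oxy}dimethylsilane | C=C/C(C)=C/CC/C(C)=C/CO[Si](C)(C)C(C)(C)C | intermediate
10 | 9-[(3E,7E)-9-(tert-butyldimethylsilyloxy)-3,7-dimethylnona-3,7-dien-1-yl]-9-borabicyclo[3.3.1]nonane | C1CC2CCCC(C1)B2CC/C(C)=C/CC/C(C)=C/CO[Si](C)(C)C(C)(C)C | intermediate
11 | (3E,7E)-9-(tert-butyldimethylsilyloxy)-3,7-dimethylnona-3,7-dien-1-ol | OCC/C(C)=C/CC/C(C)=C/CO[Si](C)(C)C(C)(C)C | intermediate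
12 | {[(2E,6E)-9-bromo-3,7-dimethylnona-2,6-dien-1-yl]oxy}(tert-butyl)dimethylsilane | BrCC/C(C)=C/CC/C(C)=C/CO[Si](C)(C)C(C)(C)C | intermediate
13 | [(3E,7E)-9-(tert-butyldimethylsilyloxy)-3,7-dimethylnona-3,7-dien-1-yl]magnesium bromide | Br[Mg]CC/C(C)=C/CC/C(C)=C/CO[Si](C)(C)C(C)(C)C | intermediate
14 | bromomagnesium (R)-6-methylhept-5-en-1-yn-4-olate | CC(C)=C[C@H](O[Mg]Br)CC#C | intermediate
15 | (3Z,5R)-3-[(4E,8E)-10-(tert-butyldimethylsilyloxy)-4,8-dimethyldeca-4,8-dien-1-ylidene]-5-(2-methylprop-1-en-1-yl)-1-oxa-2-magnesacyclopentane | CC(C)=C[C@H]1C/C(=C/CC/C(C)=C/CC/C(C)=C/CO[Si](C)(C)C(C)(C)C)[Mg]O1 | intermediate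
16 | (2Z,6E,10E)-12-(tert-butyldimethylsilyloxy)-2-[(2R)-2-hydroxy-4-methylpent-3-en-1-yl]-6,10-dimethyldodeca-2,6,10-trienoic acid | CC(C)=C[C@H](O)C/C(=C/CC/C(C)=C/CC/C(C)=C/CO[Si](C)(C)C(C)(C)C)C(=O)O | intermediate
17 | (3Z,5R)-3-[(4E,8E)-10-(tert-butyldimethylsilyloxy)-4,8-dimethyldeca-4,8-dien-1-ylidene]-5-(2-methylprop-1-en-1-yl)dihydrofuran-2(3H)-one | CC(C)=C[C@H]1C/C(=C/CC/C(C)=C/CC/C(C)=C/CO[Si](C)(C)C(C)(C)C)C(=O)O1 | intermediate
18 | (3Z,5R)-3-[(4E,8E)-10-hydroxy-4,8-dimethyldeca-4,8-dien-1-ylidene]-5-(2-methylprop-1-en-1-yl)dihydrofuran-2(3H)-one | CC(C)=C[C@H]1C/C(=C/CC/C(C)=C/CC/C(C)=C/CO)C(=O)O1 | intermediate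
19 | (2E,6E)-3,7-dimethyl-10-[(3Z,5R)-5-(2-methylprop-1-en-1-yl)-2-oxodihydrofuran-3(2H)-ylidene]deca-2,6-dienal | CC(C)=C[C@H]1C/C(=C/CC/C(C)=C/CC/C(C)=C/C=O)C(=O)O1 | intermediate
20 | 3-methylbut-2-enoic acid | CC(C)=CC(=O)O | starting material
21 | 4-bromo-3-(bromomethyl)but-2-enoic acid | OC(=O)C=C(CBr)CBr | intermediate
22 | 4-(bromomethyl)furan-2(5H)-one | BrCC1=CC(=O)OC1 | intermediate
23 | diethyl [(5-oxo-2,5-dihydrofuran-3-yl)methyl]phosphonate | CCOP(=O)(OCC)CC1=CC(=O)OC1 | intermediate
24 | lithium salt of the carbanion of 23 at the P–CH2 carbon | [Li+].CCOP(=O)(OCC)[CH-]C1=CC(=O)OC1 | intermediate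
25 | (3Z,5R)-3-[(4E,8E,10E)-4,8-dimethyl-11-(5-oxo-2,5-dihydrofuran-3-yl)undeca-4,8,10-trien-1-ylidene]-5-(2-methylprop-1-en-1-yl)dihydrofuran-2(3H)-one | CC(C)=C[C@H]1C/C(=C/CC/C(C)=C/CC/C(C)=C/C=C/C2=CC(=O)OC2)C(=O)O1 | target

**Step count**

Total step count: 12. Longest linear sequence: 9 steps (5 → 25: steps 2–9 and 12).

**Steps most likely to fail**

Step 7 (proposed new method). The carbometalation may run with the opposite regiochemistry (chain to the internal carbon), the Grignard reagent may simply deprotonate the terminal alkyne, or the alkyl-iron species may lose a β-hydride and transfer hydride instead of the chain. The fallback uses known chemistry and sets out from 4 and 12. The dianion of 4 (n-BuLi, 2.1 equiv, THF/DMPU, −78 → 0 °C) is alkylated at the acetylide carbon by 12, which makes the same C–C bond and should give (4R,10E,14E)-16-(tert-butyldimethylsilyloxy)-2,10,14-trimethylhexadeca-2,10,14-trien-6-yn-4-ol F1. Hydroxyl-directed trans-hydrostannation (Bu3SnH, [Cp*RuCl]4 cat., CH2Cl2, rt) should place tin on the alkyne carbon next to the carbinol and give (4R,6Z,10E,14E)-16-(tert-butyldimethylsilyloxy)-2,10,14-trimethyl-6-(tributylstannyl)hexadeca-2,6,10,14-tetraen-4-ol F2. Iododestannylation (I2, CH2Cl2, −78 °C) with retention should give (4R,6Z,10E,14E)-16-(tert-butyldimethylsilyloxy)-6-iodo-2,10,14-trimethylhexadeca-2,6,10,14-tetraen-4-ol F3. Iodine–lithium exchange (t-BuLi, Et2O, −78 °C), CO2 and acidification then lead through hydroxy acid 16 back to the route at 17.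

Step 1. Facial selectivity may be insufficient, or of the opposite sense, with a β,β-disubstituted enal. The fallback replaces asymmetric catalysis by resolution and sets out from 1. Propargylation with propargyl bromide and Zn (THF/aq. NH4Cl) should give racemic 6-methylhept-5-en-1-yn-4-ol F4. Lipase-catalysed acylation (Amano lipase PS, vinyl acetate, hexane, rt), with the isobutenyl group acting as the large substituent, should convert the (R)-enantiomer into (R)-6-methylhept-5-en-1-yn-4-yl acetate F5 and leave (S)-6-methylhept-5-en-1-yn-4-ol F6. After separation, methanolysis of the acetate (K2CO3, MeOH) returns to the route at 4.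

Step 12. The ambident anion may attack through the ring α-carbon, the E selectivity of the new alkene may erode, or base may isomerise the enal. The fallback replaces olefination by cross-coupling and sets out from 19. Takai olefination (CrCl2, CHI3, THF, 0 °C) should give (3Z,5R)-3-[(4E,8E,10E)-11-iodo-4,8-dimethylundeca-4,8,10-trien-1-ylidene]-5-(2-methylprop-1-en-1-yl)dihydrofuran-2(3H)-one F7. The coupling partner 4-(tributylstannyl)furan-2(5H)-one F8 is made from commercial 4-bromofuran-2(5H)-one and hexabutylditin with Pd(PPh3)4. Stille coupling of the two (Pd2(dba)3, AsPh3, CuI, NMP, rt) returns to the route at 25; the mild conditions are chosen to spare the allylic lactone.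

Further compounds
F1 | step 7 | (4R,10E,14E)-16-(tert-butyldimethylsilyloxy)-2,10,14-trimethylhexadeca-2,10,14-trien-6-yn-4-ol | CC(C)=C[C@H](O)CC#CCC/C(C)=C/CC/C(C)=C/CO[Si](C)(C)C(C)(C)C
F2 | step 7 | (4R,6Z,10E,14E)-16-(tert-butyldimethylsilyloxy)-2,10,14-trimethyl-6-(tributylstannyl)hexadeca-2,6,10,14-tetraen-4-ol | CC(C)=C[C@H](O)C/C(=C/CC/C(C)=C/CC/C(C)=C/CO[Si](C)(C)C(C)(C)C)[Sn](CCCC)(CCCC)CCCC
F3 | step 7 | (4R,6Z,10E,14E)-16-(tert-butyldimethylsilyloxy)-6-iodo-2,10,14-trimethylhexadeca-2,6,10,14-tetraen-4-ol | CC(C)=C[C@H](O)C/C(I)=C/CC/C(C)=C/CC/C(C)=C/CO[Si](C)(C)C(C)(C)C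
F4 | step 1 | racemic 6-methylhept-5-en-1-yn-4-ol | CC(C)=CC(O)CC#C
F5 | step 1 | (R)-6-methylhept-5-en-1-yn-4-yl acetate | CC(C)=C[C@H](OC(C)=O)CC#C
F6 | step 1 | (S)-6-methylhept-5-en-1-yn-4-ol | CC(C)=C[C@@H](O)CC#C
F7 | step 12 | (3Z,5R)-3-[(4E,8E,10E)-11-iodo-4,8-dimethylundeca-4,8,10-trien-1-ylidene]-5-(2-methylprop-1-en-1-yl)dihydrofuran-2(3H)-one | CC(C)=C[C@H]1C/C(=C/CC/C(C)=C/CC/C(C)=C/C=C/I)C(=O)O1
F8 | step 12 | 4-(tributylstannyl)furan-2(5H)-one | CCCC[Sn](CCCC)(CCCC)C1=CC(=O)OC1
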